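**Plan**
1. Numbering: C1 quaternary carbinol, C2 ketone, C3=C4 alkene, C5 CHOH, C6 CHOBz, C7 CH2OBz. The only ring is the C1–C6 carbocycle.
2. Retrosynthesis first simplifies the functional groups. C2=O goes back to an allylic CH2, C3=C4/C5–OH goes back through a C4–C5 epoxide to a C4=C5 alkene, and the C7 benzoate goes back onto the C1 oxygen of a C7 aldehyde.
3. This exposes a cyclohex-4-ene in which C1 (oxygen plus formyl carbon C7) and C6 (benzoate, allylic to C4=C5) are vicinal. That is an ortho Diels–Alder retron, and the cuts are C1–C6 and C2–C3.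
4. Forward, a C3–C6 dienyl benzoate and a C1/C2/C7 2-benzoyloxyacrolein, each carrying one benzoate of the target, close the ring in a single [4+2] step. All later steps are functional-group changes on that ring.
5. Stereochemistry: C1 comes from a chiral primary ammonium catalyst and C6 from the E diene geometry with endo addition. C5 comes from epoxidation trans to the C6 benzoate and syn to the C1 hydroxyl, and the C5–O bond is kept afterwards.

Key step: step 4

Remark on names: all locants follow the numbering of the plan, not lowest-locant rules.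
Assumption: with other dienes the L,L-derived triamine salt forms the new bond at the α-carbon on the face that corresponds to the (1S) cycloadduct, and the same sense is assumed here. If the oxygenated acyclic diene reverses it, the D,D-derived enantiomer of the catalyst is used and nothing else changes. The triamine is a known compound and its preparation is not counted.

**Step 1**
Reactants: 1 crotonaldehyde; 2 benzoyl chloride
Product: 4 (E)-buta-1,3-dien-1-yl benzoate, via potassium dienolate 3 (not isolated)
Conditions: t-BuOK, THF, −78 °C; then 2, −78 °C to rt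
Reagents that add atoms: potassium tert-butoxide, CC(C)(C)[O-].[K+] (supplies only the K+ of 3)
Why: γ-Deprotonation of the s-trans enal gives the extended E dienolate, which the hard acyl chloride captures on oxygen (dienolate O-acylation), so the E enol ester that can reach a reactive s-cis diene conformation results.

**Step 2**
Reactants: 5 2,2-dimethyl-1,3-dioxan-5-one; 2 benzoyl chloride
Product: 7 2,2-dimethyl-4H-1,3-dioxin-5-yl benzoate, via potassium enolate 6 (not isolated)
Conditions: KN(SiMe3)2, THF, −78 °C; then 2, −78 to 0 °C
Reagents that add atoms: KN(SiMe3)2, C[Si](C)(C)[N-][Si](C)(C)C.[K+] (supplies only the K+ of 6)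
Why: The potassium enolate of the symmetrical ketone is acylated on oxygen by the acid chloride (enol ester formation), which turns the dioxanone into a 4H-1,3-dioxin primed for cycloreversion.

**Step 3**
Reactants: 7 2,2-dimethyl-4H-1,3-dioxin-5-yl benzoate
Product: 8 2-benzoyloxyacrolein (3-oxoprop-1-en-2-yl benzoate)
Conditions: toluene, 110 °C, acetone distilled off; used directly
Reagents that add atoms: none
Why: Retro-hetero-Diels–Alder cleavage of the 4H-1,3-dioxin is driven by loss of volatile acetone and is an established entry to 2-acyloxyacroleins.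

**Step 4**
Reactants: 4 (E)-buta-1,3-dien-1-yl benzoate; 8 2-benzoyloxyacrolein
Product: 9 (1S,6S)-1,6-bis(benzoyloxy)cyclohex-4-ene-1-carbaldehyde (formyl cis to the C6 benzoate)
Conditions: (2S)-N-[(2S)-2-amino-3-phenylpropyl]-4-methyl-1-(pyrrolidin-1-yl)pentan-2-amine (10 mol %), C6F5SO3H (27.5 mol %), H2O (10 mol %), EtNO2, 0 °C to rt, excess 4
Reagents that add atoms: none
Why: The primary amino group of the catalyst condenses reversibly with 8 to a protonated aldimine whose lowered LUMO engages the s-cis conformer of 4 in a concerted, asynchronous [4+2] cycloaddition, and hydrolysis of the product iminium ion returns the catalyst. The closest known reactions are the enantioselective Diels–Alder additions of α-acyloxyacroleins to cyclic and acyclic dienes under chiral primary ammonium catalysis and the iminium-catalysed additions of enals to 1-acyloxybutadienes. The six-membered carbocycle closes intermolecularly and suprafacially on both partners, with C2–C3 as the leading bond and C1–C6 following. C1 is set by the catalyst, whose side chains screen one face of the iminium ion so that the diene reaches the α-carbon from the open face, and C6 is set relative to C1 by the E geometry of the enol ester together with the endo position of the iminium carbon, which puts C7 cis and the C1 oxygen trans to the C6 benzoate. The step needs ortho regiochemistry, which follows from pairing the largest HOMO coefficient at the unsubstituted diene terminus C3 with the largest LUMO coefficient at the β-carbon C2. It also needs endo selectivity, which rests on secondary overlap of the C=N+ unit with the diene and on the absence of the bridging CH2 that pushes α-substituted acroleins into exo addition with cyclopentadiene.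

**Step 5**
Reactants: 9 (1S,6S)-1,6-bis(benzoyloxy)cyclohex-4-ene-1-carbaldehyde
Product: 11 [(1R,6S)-6-(benzoyloxy)-1-hydroxycyclohex-4-en-1-yl]methyl benzoate, via primary alcohol 10 (not isolated)
Conditions: NaBH4, MeOH–THF, −20 °C; aq. NH4Cl work-up; then DBU (10 mol %), CH2Cl2, rt
Reagents that add atoms: none
Why: Borohydride reduces only the aldehyde, and the new primary alcohol takes over the neighbouring tertiary benzoate by base-catalysed 1,2-acyl migration through a five-membered orthoester, a shift for which the 6,7-dibenzoate with free tertiary C1–OH is the thermodynamic sink of all benzoyl positions, so C1 and C6 keep their configuration.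

**Step 6**
Reactants: 11 [(1R,6S)-6-(benzoyloxy)-1-hydroxycyclohex-4-en-1-yl]methyl benzoate
Product: 12 [(1R,4R,5R,6S)-6-(benzoyloxy)-4,5-epoxy-1-hydroxycyclohexyl]methyl benzoate (oxirane trans to C6–OBz and cis to C1–OH)
Conditions: mCPBA, CH2Cl2, 0 °C to rt
Reagents that add atoms: mCPBA, O=C(OO)c1cccc(Cl)c1
Why: In this Prilezhaev epoxidation the preferred half-chair (CH2OBz equatorial, C1–OH axial, C6–OBz pseudoaxial) lets the axial homoallylic hydroxyl hydrogen-bond the peracid on the lower face (Henbest effect) while the benzoate blocks the upper face, so both effects deliver oxygen trans to C6–OBz and set C4 and C5.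

**Step 7**
Reactants: 12 [(1R,4R,5R,6S)-6-(benzoyloxy)-4,5-epoxy-1-hydroxycyclohexyl]methyl benzoate
Product: 15 [(1R,5R,6S)-6-(benzoyloxy)-1,5-dihydroxycyclohex-3-en-1-yl]methyl benzoate, via hydroxy selenide 13 (not isolated), via selenoxide 14 (not isolated)
Conditions: (PhSe)2, NaBH4, EtOH–THF, 0 °C to rt; AcOH; then 30% H2O2, THF, 0 °C to rt
Reagents that add atoms: diphenyl diselenide, c1ccc(cc1)[Se][Se]c1ccccc1 (PhSe group of 13 and 14 only); hydrogen peroxide, OO (selenoxide oxygen of 14 only)
Why: In this organoselenium epoxide-to-allylic-alcohol transposition the soft selenolate opens the oxirane by SN2 attack at C4, the carbon remote from the deactivating and bulky C6 benzoate and the one that gives the trans-diaxial product (Fürst–Plattner rule), so the C5–O bond and its configuration stay untouched, and the derived selenoxide undergoes syn elimination away from the carbinol carbon towards C3–H, the normal course for β-hydroxy selenoxides, which places the alkene at C3=C4.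

**Step 8**
Reactants: 15 [(1R,5R,6S)-6-(benzoyloxy)-1,5-dihydroxycyclohex-3-en-1-yl]methyl benzoate
Product: 16 [(1R,5R,6S)-6-(benzoyloxy)-5-(tert-butyldimethylsilyloxy)-1-hydroxycyclohex-3-en-1-yl]methyl benzoate
Conditions: TBSCl, imidazole, DMF, rt
Reagents that add atoms: TBSCl, CC(C)(C)[Si](C)(C)Cl
Why: In this standard silyl ether formation TBSCl with imidazole reacts with the secondary allylic C5–OH but not with the tertiary C1–OH, and the bulky ether later shields C5–H and blocks benzoyl migration during the oxidation.

**Step 9**
Reactants: 16 [(1R,5R,6S)-6-(benzoyloxy)-5-(tert-butyldimethylsilyloxy)-1-hydroxycyclohex-3-en-1-yl]methyl benzoate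
Product: 18 [(1R,5R,6S)-6-(benzoyloxy)-5-(tert-butyldimethylsilyloxy)-1-hydroxy-2-oxocyclohex-3-en-1-yl]methyl benzoate, via C2 allylic alcohol 17 (not isolated)
Conditions: SeO2, 1,4-dioxane, 90 °C; filtration; then Dess–Martin periodinane, CH2Cl2, rt
Reagents that add atoms: selenium dioxide, O=[Se]=O
Why: In the Riley oxidation the ene step puts selenium on C4 and removes a C2–H, because the other orientation would build positive charge on C4 next to the C5–O dipole and would have to break the shielded C5–H, and the following [2,3]-shift returns oxygen to C2 and the alkene to C3=C4 without net transposition, after which Dess–Martin oxidation converges both C2 epimers on the ketone without touching the tertiary alcohol, so the transient C2 centre is of no consequence.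

**Step 10**
Reactants: 18 [(1R,5R,6S)-6-(benzoyloxy)-5-(tert-butyldimethylsilyloxy)-1-hydroxy-2-oxocyclohex-3-en-1-yl]methyl benzoate
Product: 19 [(1R,5R,6S)-6-(benzoyloxy)-1,5-dihydroxy-2-oxocyclohex-3-en-1-yl]methyl benzoate (CNP0212960.1)
Conditions: HF·pyridine, THF, 0 °C to rt
Reagents that add atoms: none
Why: Acidic fluoride cleaves the Si–O bond without forming a free alkoxide, so neither C6-to-C5 benzoyl migration nor base-induced degradation of the γ-hydroxy enone can start, and no stereocentre is involved.

**Compound list**
1 | crotonaldehyde | C/C=C/C=O | starting material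
2 | benzoyl chloride | O=C(Cl)c1ccccc1 | starting material
3 | potassium (1E)-buta-1,3-dien-1-olate (not isolated) | [K+].[O-]/C=C/C=C | intermediate
4 | (E)-buta-1,3-dien-1-yl benzoate | O=C(O/C=C/C=C)c1ccccc1 | intermediate
5 | 2,2-dimethyl-1,3-dioxan-5-one | CC1(C)OCC(=O)CO1 | starting material
6 | potassium 2,2-dimethyl-4H-1,3-dioxin-5-olate (not isolated) | [K+].CC1(C)OCC([O-])=CO1 | intermediate
7 | 2,2-dimethyl-4H-1,3-dioxin-5-yl benzoate | CC1(C)OCC(OC(=O)c2ccccc2)=CO1 | intermediate
8 | 2-benzoyloxyacrolein | O=CC(=C)OC(=O)c1ccccc1 | intermediate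
9 | (1S,6S)-1,6-bis(benzoyloxy)cyclohex-4-ene-1-carbaldehyde | O=C[C@]1(OC(=O)c2ccccc2)CCC=C[C@@H]1OC(=O)c1ccccc1 | intermediate
10 | (1R,6S)-1-(hydroxymethyl)cyclohex-4-ene-1,6-diyl dibenzoate (not isolated) | OC[C@]1(OC(=O)c2ccccc2)CCC=C[C@@H]1OC(=O)c1ccccc1 | intermediate
11 | [(1R,6S)-6-(benzoyloxy)-1-hydroxycyclohex-4-en-1-yl]methyl benzoate | O=C(OC[C@]1(O)CCC=C[C@@H]1OC(=O)c1ccccc1)c1ccccc1 | intermediate
12 | [(1R,4R,5R,6S)-6-(benzoyloxy)-4,5-epoxy-1-hydroxycyclohexyl]methyl benzoate | O=C(OC[C@]1(O)CC[C@H]2O[C@H]2[C@@H]1OC(=O)c1ccccc1)c1ccccc1 | intermediate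
13 | [(1R,4S,5S,6S)-6-(benzoyloxy)-1,5-dihydroxy-4-(phenylselanyl)cyclohexyl]methyl benzoate (not isolated) | O=C(OC[C@]1(O)CC[C@H]([Se]c2ccccc2)[C@@H](O)[C@@H]1OC(=O)c1ccccc1)c1ccccc1 | intermediate
14 | selenoxide of 13, both configurations at selenium (not isolated) | O=C(OC[C@]1(O)CC[C@H]([Se](=O)c2ccccc2)[C@@H](O)[C@@H]1OC(=O)c1ccccc1)c1ccccc1 | intermediate
15 | [(1R,5R,6S)-6-(benzoyloxy)-1,5-dihydroxycyclohex-3-en-1-yl]methyl benzoate | O=C(OC[C@]1(O)CC=C[C@@H](O)[C@@H]1OC(=O)c1ccccc1)c1ccccc1 | intermediate
16 | [(1R,5R,6S)-6-(benzoyloxy)-5-(tert-butyldimethylsilyloxy)-1-hydroxycyclohex-3-en-1-yl]methyl benzoate | O=C(OC[C@]1(O)CC=C[C@@H](O[Si](C)(C)C(C)(C)C)[C@@H]1OC(=O)c1ccccc1)c1ccccc1 | intermediate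
17 | [(1S,5R,6S)-6-(benzoyloxy)-5-(tert-butyldimethylsilyloxy)-1,2-dihydroxycyclohex-3-en-1-yl]methyl benzoate, either configuration at C2 (not isolated) | O=C(OC[C@]1(O)C(O)C=C[C@@H](O[Si](C)(C)C(C)(C)C)[C@@H]1OC(=O)c1ccccc1)c1ccccc1 | intermediate
18 | [(1R,5R,6S)-6-(benzoyloxy)-5-(tert-butyldimethylsilyloxy)-1-hydroxy-2-oxocyclohex-3-en-1-yl]methyl benzoate | O=C(OC[C@]1(O)C(=O)C=C[C@@H](O[Si](C)(C)C(C)(C)C)[C@@H]1OC(=O)c1ccccc1)c1ccccc1 | intermediate
19 | [(1R,5R,6S)-6-(benzoyloxy)-1,5-dihydroxy-2-oxocyclohex-3-en-1-yl]methyl benzoate | O=C(OC[C@]1(O)C(=O)C=C[C@@H](O)[C@@H]1OC(=O)c1ccccc1)c1ccccc1 | target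

Total step count: 10
Longest linear sequence: 9 steps (5 to 19, steps 2 to 10)

**Steps most likely to fail**

Step 4. The endo preference may be too small for an α-substituted iminium ion, and enantiofacial control may erode with an acyclic oxygenated diene. The acidic salt may also hydrolyse the enol ester or be acylated by the dienophile.

The fallback moves the source of chirality from the catalyst to the diene and keeps the same two bonds. It sets out from 1 (through dienolate 3) and 8. The dienolate is acylated with (S)-O-methylmandeloyl chloride to (E)-buta-1,3-dien-1-yl (S)-2-methoxy-2-phenylacetate F1, which is heated with 8 in toluene without any acid. The cis cycloadduct of the required facial series, (1S,6S)-1-(benzoyloxy)-1-formylcyclohex-4-en-6-yl (S)-2-methoxy-2-phenylacetate F2, is a diastereomer of every other adduct and should be separable by chromatography or crystallisation. LiAlH4 in THF then removes all acyl groups and reduces the aldehyde to (1R,6S)-1-(hydroxymethyl)cyclohex-4-ene-1,6-diol F3. Benzoylation with two equivalents of 2 in pyridine at 0 °C esterifies the primary and the secondary hydroxyl but not the tertiary one, which rejoins the route at 11.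

Step 9. The ene reaction may be too slow on a 1,2-disubstituted alkene that is deactivated by the C5 oxygen and flanked by a quaternary carbon. Long heating could then bring desilylation and acyl migration.

The fallback replaces the pericyclic oxidation by hydrogen-atom abstraction and sets out from 16. Rh2(cap)4 (cap = ε-caprolactamate, 1 mol %) and aqueous t-BuOOH in 1,2-dichloroethane at 40 °C generate tert-butylperoxyl radicals that remove a C2–H. The allyl radical is trapped as [(5R,6S)-6-(benzoyloxy)-2-(tert-butylperoxy)-5-(tert-butyldimethylsilyloxy)-1-hydroxycyclohex-3-en-1-yl]methyl benzoate F4, which loses tert-butanol under the reaction conditions and rejoins the route at 18. Site control then rests only on the bulk of the silyl ether around C5–H and C4, so chromatographic removal of a transposed isomer must be expected.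

Step 7. The basic borate medium may start C6-to-C5 benzoyl migration or ethanolysis at the alkoxide stage. Excess peroxide may over-oxidise the new alkene.

The fallback avoids both selenium and alkoxides and sets out from 12. LiBr and AcOH in THF open the oxirane at C4 under weakly acidic conditions to [(1R,4S,5S,6S)-6-(benzoyloxy)-4-bromo-1,5-dihydroxycyclohexyl]methyl benzoate F5. TBSOTf and 2,6-lutidine in CH2Cl2 at −78 to 0 °C silylate C5–OH to [(1R,4S,5S,6S)-6-(benzoyloxy)-4-bromo-5-(tert-butyldimethylsilyloxy)-1-hydroxycyclohexyl]methyl benzoate F6. DBU in toluene at 90 °C then effects anti E2 elimination. Only C3 carries a hydrogen anti to the C4 bromide (C5–H is syn to it), so the alkene forms at C3=C4 and the route is rejoined at 16, with steps 7 and 8 both replaced.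

**Further compounds**
F1 | step 4 | (E)-buta-1,3-dien-1-yl (S)-2-methoxy-2-phenylacetate | CO[C@H](C(=O)O/C=C/C=C)c1ccccc1
F2 | step 4 | (1S,6S)-1-(benzoyloxy)-1-formylcyclohex-4-en-6-yl (S)-2-methoxy-2-phenylacetate | O=C[C@]1(OC(=O)c2ccccc2)CCC=C[C@@H]1OC(=O)[C@@H](OC)c1ccccc1
F3 | step 4 | (1R,6S)-1-(hydroxymethyl)cyclohex-4-ene-1,6-diol | OC[C@]1(O)CCC=C[C@@H]1O
F4 | step 9 | [(5R,6S)-6-(benzoyloxy)-2-(tert-butylperoxy)-5-(tert-butyldimethylsilyloxy)-1-hydroxycyclohex-3-en-1-yl]methyl benzoate | O=C(OC[C@]1(O)C(OOC(C)(C)C)C=C[C@@H](O[Si](C)(C)C(C)(C)C)[C@@H]1OC(=O)c1ccccc1)c1ccccc1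
F5 | step 7 | [(1R,4S,5S,6S)-6-(benzoyloxy)-4-bromo-1,5-dihydroxycyclohexyl]methyl benzoate | O=C(OC[C@]1(O)CC[C@H](Br)[C@@H](O)[C@@H]1OC(=O)c1ccccc1)c1ccccc1
F6 | step 7 | [(1R,4S,5S,6S)-6-(benzoyloxy)-4-bromo-5-(tert-butyldimethylsilyloxy)-1-hydroxycyclohexyl]methyl benzoate | O=C(OC[C@]1(O)CC[C@H](Br)[C@@H](O[Si](C)(C)C(C)(C)C)[C@@H]1OC(=O)c1ccccc1)c1ccccc1
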